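The C9 quaternary methyl (C20) lying next to the C1=C10 alkene at the junction of rings A and B (ring A = C1–C5 and C10; ring B = C5–C10) is read as the remnant of a C9–C10 cyclopropane: a C1 radical beside that ring breaks C10–C20 and leaves both the methyl and the alkene. The key step therefore adds CH2 across the tetrasubstituted C9=C10 bond of a bicyclic allylic alcohol; the C1 hydroxyl carries the zinc carbenoid to its own face and sets C9 and C10 in one operation. The precursor is octalinol 16, bearing the C4 methyl/ester pair, the C8 methyl and a silyl-protected two-carbon arm (C11–C12) on C9.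

Key step: step 11

Remark: halimane numbering is used for atoms throughout (C18 = ester carbon on C4, C19 = methyl on C4, C17 = methyl on C8, C20 = methyl on C9, C11–C16 = side chain).

Assumption: the antipode named for each chiral catalyst in steps 1 and 10 is the one expected from the accepted transition-state models; if a trial shows the opposite sense, the mirror-image catalyst is used and nothing else changes. The pseudo-enantiomer of the catalyst in step 6 is chosen by trial so that 11 is formed.

Step 1
Reactants: 1 3-(tert-butyldimethylsilyloxy)propanal; 2 (E)-crotylboronic acid pinacol ester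
Product: 3 (3S,4R)-1-(tert-butyldimethylsilyloxy)-4-methylhex-5-en-3-ol
Conditions: (R)-3,3'-bis(2,4,6-triisopropylphenyl)-1,1'-binaphthyl-2,2'-diyl hydrogen phosphate (5 mol%), PhMe, −30 °C; aq. NaHCO3 work-up
Reagents that add atoms: none
Why: Acid-catalysed asymmetric crotylboration of an aldehyde through a closed six-membered chair transition state: the E-boronate should give the anti adduct and the chiral phosphoric acid the absolute sense, so the future C8 methyl centre (C4 of 3, R) is set here, while the carbinol centre is a placeholder that is oxidised in step 8.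

Step 2
Reactants: 3 homoallylic alcohol
Product: 4 (3S,4R)-3-(benzyloxy)-1-(tert-butyldimethylsilyloxy)-4-methylhex-5-ene
Conditions: NaH, BnBr, Bu4NI (cat.), THF, 0 °C to rt
Reagents that add atoms: benzyl bromide, BrCc1ccccc1
Why: Williamson etherification of the sodium alkoxide masks the future C9 oxygen with a group that survives ozone, strong base and enamine catalysis and is later removed by the same hydrogenation that sets C5; no stereocentre is touched.

Step 3
Reactants: 4 benzyl ether
Product: 6 (2R,3S)-3-(benzyloxy)-5-(tert-butyldimethylsilyloxy)-2-methylpentan-1-ol, via aldehyde 5 (not isolated)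
Conditions: O3, CH2Cl2/MeOH, −78 °C; then NaBH4, −78 °C to rt
Reagents that add atoms: ozone, [O-][O+]=O
Why: Ozonolysis of the terminal alkene and in situ borohydride reduction of the aldehyde at low temperature give the primary alcohol (future C7) before the α-stereocentre of the aldehyde can epimerise.

Step 4
Reactants: 6 primary alcohol
Product: 7 (3S,4S)-3-(benzyloxy)-1-(tert-butyldimethylsilyloxy)-5-iodo-4-methylpentane
Conditions: I2, PPh3, imidazole, CH2Cl2, 0 °C to rt
Reagents that add atoms: iodine, II
Why: Appel-type iodination converts the primary alcohol into the iodide by SN2 displacement of the oxyphosphonium group, leaving the neighbouring stereocentres untouched (the descriptor at C8 changes only because iodine raises the priority of C7).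

Step 5
Reactants: 7 iodide; 8 methyl 2-methyl-3-oxobutanoate
Product: 9 methyl (6R,7S)-7-(benzyloxy)-9-(tert-butyldimethylsilyloxy)-2,6-dimethyl-3-oxononanoate (both C2 epimers)
Conditions: 8, LDA (2.1 equiv), THF, 0 °C; then 7, DMPU, 0 °C to rt; NH4Cl quench
Reagents that add atoms: none
Why: γ-Alkylation of an acetoacetate dianion: the terminal, more basic carbanion of the dilithio derivative of 8 displaces the primary iodide (SN2), joining C6 to C7 and completing the C4–C12 chain; C4 (C2 of 9) stays epimerisable and is fixed in step 6.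

Step 6
Reactants: 9 β-keto ester; 10 but-3-en-2-one
Product: 12 methyl (1S)-2-[(3R,4S)-4-(benzyloxy)-6-(tert-butyldimethylsilyloxy)-3-methylhexyl]-1-methyl-4-oxocyclohex-2-ene-1-carboxylate, via Michael adduct 11 (not isolated)
Conditions: 10, 9-O-(9-phenanthryl)cupreidine or 9-O-(9-phenanthryl)cupreine (10 mol%, the pseudo-enantiomer selected for (2S)-11), CH2Cl2, rt; then pyrrolidine (30 mol%), AcOH (30 mol%), PhMe, 80 °C
Reagents that add atoms: none
Why: Robinson annulation: the bifunctional cinchona alkaloid (quinuclidine base, phenol hydrogen-bond donor) catalyses the Michael addition of the β-keto ester to the enone and should set the C4 quaternary centre (S) by catalyst control, after which the enamine of the unhindered methyl ketone attacks the neopentyl C5 ketone in a six-membered closure and dehydration gives the ring A enone.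

Step 7
Reactants: 12 ring A enone
Product: 13 methyl (1S,2R)-2-[(3R,4S)-6-(tert-butyldimethylsilyloxy)-4-hydroxy-3-methylhexyl]-1-methyl-4-oxocyclohexane-1-carboxylate
Conditions: H2 (1 atm), Pd(OH)2/C, EtOAc, rt
Reagents that add atoms: none
Why: Heterogeneous syn hydrogenation: the C5=C10 alkene should bind the metal on the face opposite the C4 ester, the larger and pseudoaxial C4 substituent, so hydrogen reaches C5 cis to the C4 methyl (5R, C2 of 13), and the benzyl ether is hydrogenolysed in the same flask.

Step 8
Reactants: 13 hydroxy ketone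
Product: 14 methyl (1S,2R)-2-[(3R)-6-(tert-butyldimethylsilyloxy)-3-methyl-4-oxohexyl]-1-methyl-4-oxocyclohexane-1-carboxylate
Conditions: Dess–Martin periodinane, NaHCO3, CH2Cl2, rt
Reagents that add atoms: none
Why: Dess–Martin oxidation of the secondary alcohol gives the C9 ketone under buffered, non-enolising conditions, so the adjacent C8 centre is preserved.

Step 9
Reactants: 14 diketone
Product: 15 methyl (1S,6R,8aR)-5-[2-(tert-butyldimethylsilyloxy)ethyl]-1,6-dimethyl-4-oxo-1,2,3,4,6,7,8,8a-octahydronaphthalene-1-carboxylate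
Conditions: pyrrolidine, AcOH, PhMe, 70 °C; aq. AcOH/NaOAc work-up
Reagents that add atoms: none
Why: Intramolecular enamine aldol condensation: pyrrolidine condenses with the unhindered ring ketone, the C10 enamine carbon adds to the C9 ketone in a six-membered closure (the C2 enamine could only form an eight-membered ring and reverts), and dehydration through the iminium gives the conjugated tetrasubstituted C9=C10 enone under mildly acidic conditions chosen so that the α-branched chain ketone is not enolised at C8 and the β-silyloxy group is not eliminated.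

Step 10
Reactants: 15 bicyclic enone
Product: 16 methyl (1S,4S,6R,8aR)-5-[2-(tert-butyldimethylsilyloxy)ethyl]-4-hydroxy-1,6-dimethyl-1,2,3,4,6,7,8,8a-octahydronaphthalene-1-carboxylate
Conditions: (R)-tetrahydro-1-methyl-3,3-diphenyl-1H,3H-pyrrolo[1,2-c][1,3,2]oxazaborole (20 mol%), BH3·SMe2, THF, −30 °C; MeOH quench, aqueous work-up
Reagents that add atoms: none
Why: Corey–Bakshi–Shibata reduction: the oxazaborolidine binds the carbonyl oxygen anti to the larger alkenyl (C10) side and delivers hydride to the face that gives the 1S alcohol by reagent control, placing the hydroxyl on the same face as H5, which is also the pseudoaxial orientation favoured by allylic strain with C11.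

Step 11
Reactants: 16 bicyclic C9=C10 allylic alcohol with the hydroxyl on C1
Product: 17 methyl (1S,4S,4aR,5S,6R,8aR)-5-[2-(tert-butyldimethylsilyloxy)ethyl]-4-hydroxy-1,6-dimethyl-4a,5-methanodecahydronaphthalene-1-carboxylate (cyclopropane CH2 = C20 across C9–C10 and cis to the hydroxyl)
Conditions: Et2Zn, CH2I2, CH2Cl2, 0 °C to rt
Reagents that add atoms: diiodomethane, ICI
Why: Et2Zn turns the C1 hydroxyl into a zinc alkoxide, and the iodomethylzinc carbenoid bound to that oxygen transfers CH2 to C9=C10 through a concerted butterfly-type transition state, the closest known reaction being the hydroxyl-directed Simmons–Smith cyclopropanation of cyclohex-2-enols. The three-membered ring (C9–C20–C10) closes by a single suprafacial [2+1] methylene addition, both new bonds forming on one alkene face without an intermediate. C9 and C10 are set together by the C1 carbinol centre: since the carbenoid stays tethered to oxygen, C20 enters cis to the hydroxyl, which puts the future C9 methyl cis to the C8 methyl and leaves C11 on the opposite face. Only π-facial selectivity is needed, because 16 holds one alkene; it is secured by allylic 1,3-strain between the C1 oxygen and C11, which turns the C–O bond pseudoaxial over the face to be attacked, and by the silyl cap on the C12 oxygen, which keeps that homoallylic oxygen from competing as a directing group. The electron-rich tetrasubstituted alkene is a good acceptor for the electrophilic carbenoid, and the ester and silyl ether are inert to it.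

Step 12
Reactants: 17 cyclopropane-fused decalinol
Product: 18 O-(1H-imidazol-1-ylcarbonothioyl) derivative of 17 at the C1 oxygen
Conditions: 1,1'-thiocarbonyldiimidazole, DMAP (cat.), ClCH2CH2Cl, 60 °C
Reagents that add atoms: 1,1'-thiocarbonyldiimidazole, S=C(n1ccnc1)n1ccnc1
Why: Acylation of the hindered secondary alcohol with thiocarbonyldiimidazole under neutral conditions gives the radical precursor without ionising the cyclopropylcarbinyl C–O bond; the C1 configuration is irrelevant from here on.

Step 13
Reactants: 18 thiocarbonylimidazolide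
Product: 19 methyl (1S,5S,6R,8aR)-5-[2-(tert-butyldimethylsilyloxy)ethyl]-1,5,6-trimethyl-1,2,3,5,6,7,8,8a-octahydronaphthalene-1-carboxylate
Conditions: Bu3SnH (3 equiv, 0.5 M), AIBN (cat.), PhMe, 90 °C
Reagents that add atoms: none
Why: Barton–McCombie deoxygenation generates the C1 radical, a cyclopropylcarbinyl radical whose singly occupied orbital is nearly parallel to the C10–C20 bond (C20 stands perpendicular to ring A, whereas C10–C9 lies near the nodal plane), so that bond breaks and the primary C20 radical is reduced by the concentrated tin hydride before it can reclose or ring-expand, giving the C9 methyl with retention at C9 and the C1=C10 alkene.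

Step 14
Reactants: 19 silyl ether
Product: 20 methyl (1S,5S,6R,8aR)-5-(2-hydroxyethyl)-1,5,6-trimethyl-1,2,3,5,6,7,8,8a-octahydronaphthalene-1-carboxylate
Conditions: TBAF, THF, 0 °C to rt
Reagents that add atoms: none
Why: Fluoride-mediated cleavage of the primary silyl ether frees the C12 alcohol; the hindered methyl ester on the quaternary C4 is not affected.

Step 15
Reactants: 20 primary alcohol
Product: 21 methyl (1S,5S,6R,8aR)-5-(2-iodoethyl)-1,5,6-trimethyl-1,2,3,5,6,7,8,8a-octahydronaphthalene-1-carboxylate
Conditions: I2, PPh3, imidazole, CH2Cl2, 0 °C to rt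
Reagents that add atoms: iodine, II
Why: Appel-type iodination of the primary alcohol (SN2 on the oxyphosphonium intermediate) gives the C12 iodide; the trisubstituted alkene does not react with the phosphonium iodide reagent.

Step 16
Reactants: 21 iodide
Product: 22 methyl (1S,5S,6R,8aR)-5-(but-3-yn-1-yl)-1,5,6-trimethyl-1,2,3,5,6,7,8,8a-octahydronaphthalene-1-carboxylate
Conditions: LiC≡CH·H2NCH2CH2NH2, DMSO, rt
Reagents that add atoms: lithium acetylide ethylenediamine complex, [Li+].[C-]#C.NCCN
Why: SN2 alkynylation of an unhindered primary iodide with lithium acetylide in a dipolar aprotic solvent forms C12–C13; the ester on the quaternary C4 is too hindered to be attacked at room temperature.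

Step 17
Reactants: 22 terminal alkyne
Product: 25 methyl (1S,5S,6R,8aR)-5-[(3E)-5-hydroxy-3-methylpent-3-en-1-yl]-1,5,6-trimethyl-1,2,3,5,6,7,8,8a-octahydronaphthalene-1-carboxylate, via alkenylalane 23 (not isolated), via lithium aluminate 24 (not isolated)
Conditions: AlMe3, Cp2ZrCl2 (25 mol%), CH2Cl2, rt; then n-BuLi, THF, −78 °C; (CH2O)n, −78 °C to rt
Reagents that add atoms: trimethylaluminium, C[Al](C)C; formaldehyde (as paraformaldehyde), C=O
Why: Zirconium-catalysed carboalumination of the terminal alkyne adds methyl and aluminium syn (methyl to C13, aluminium to C14), which fixes the 13E geometry, and the derived lithium aluminate is hydroxymethylated by formaldehyde with retention of alkene geometry.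

Step 18
Reactants: 25 allylic alcohol
Product: 26 methyl (1S,5S,6R,8aR)-5-[(3E)-5-(formyloxy)-3-methylpent-3-en-1-yl]-1,5,6-trimethyl-1,2,3,5,6,7,8,8a-octahydronaphthalene-1-carboxylate (CNP0188193.1)
Conditions: HCO2H, DCC, DMAP (cat.), CH2Cl2, 0 °C
Reagents that add atoms: formic acid, O=CO
Why: Steglich esterification of the primary allylic alcohol with carbodiimide-activated formic acid gives the formate under neutral conditions that leave the methyl ester and both alkenes unchanged.

Compound list
1 | 3-(tert-butyldimethylsilyloxy)propanal | O=CCCO[Si](C)(C)C(C)(C)C | starting material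
2 | (E)-crotylboronic acid pinacol ester | C/C=C/CB1OC(C)(C)C(C)(C)O1 | starting material
3 | (3S,4R)-1-(tert-butyldimethylsilyloxy)-4-methylhex-5-en-3-ol | C=C[C@@H](C)[C@@H](O)CCO[Si](C)(C)C(C)(C)C | intermediate
4 | (3S,4R)-3-(benzyloxy)-1-(tert-butyldimethylsilyloxy)-4-methylhex-5-ene | C=C[C@@H](C)[C@@H](OCc1ccccc1)CCO[Si](C)(C)C(C)(C)C | intermediate
5 | (2S,3S)-3-(benzyloxy)-5-(tert-butyldimethylsilyloxy)-2-methylpentanal (formed and reduced in the flask of step 3) | O=C[C@@H](C)[C@@H](OCc1ccccc1)CCO[Si](C)(C)C(C)(C)C | intermediate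
6 | (2R,3S)-3-(benzyloxy)-5-(tert-butyldimethylsilyloxy)-2-methylpentan-1-ol | OC[C@@H](C)[C@@H](OCc1ccccc1)CCO[Si](C)(C)C(C)(C)C | intermediate
7 | (3S,4S)-3-(benzyloxy)-1-(tert-butyldimethylsilyloxy)-5-iodo-4-methylpentane | IC[C@@H](C)[C@@H](OCc1ccccc1)CCO[Si](C)(C)C(C)(C)C | intermediate
8 | methyl 2-methyl-3-oxobutanoate | COC(=O)C(C)C(C)=O | starting material
9 | methyl (6R,7S)-7-(benzyloxy)-9-(tert-butyldimethylsilyloxy)-2,6-dimethyl-3-oxononanoate (both C2 epimers) | COC(=O)C(C)C(=O)CC[C@@H](C)[C@@H](OCc1ccccc1)CCO[Si](C)(C)C(C)(C)C | intermediate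
10 | but-3-en-2-one | C=CC(C)=O | starting material
11 | methyl (2S,6R,7S)-7-(benzyloxy)-9-(tert-butyldimethylsilyloxy)-2,6-dimethyl-3-oxo-2-(3-oxobutyl)nonanoate (formed and cyclised in the flask of step 6) | COC(=O)[C@@](C)(CCC(C)=O)C(=O)CC[C@@H](C)[C@@H](OCc1ccccc1)CCO[Si](C)(C)C(C)(C)C | intermediate
12 | methyl (1S)-2-[(3R,4S)-4-(benzyloxy)-6-(tert-butyldimethylsilyloxy)-3-methylhexyl]-1-methyl-4-oxocyclohex-2-ene-1-carboxylate | COC(=O)[C@@]1(C)CCC(=O)C=C1CC[C@@H](C)[C@@H](OCc1ccccc1)CCO[Si](C)(C)C(C)(C)C | intermediate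
13 | methyl (1S,2R)-2-[(3R,4S)-6-(tert-butyldimethylsilyloxy)-4-hydroxy-3-methylhexyl]-1-methyl-4-oxocyclohexane-1-carboxylate | COC(=O)[C@@]1(C)CCC(=O)C[C@H]1CC[C@@H](C)[C@@H](O)CCO[Si](C)(C)C(C)(C)C | intermediate
14 | methyl (1S,2R)-2-[(3R)-6-(tert-butyldimethylsilyloxy)-3-methyl-4-oxohexyl]-1-methyl-4-oxocyclohexane-1-carboxylate | COC(=O)[C@@]1(C)CCC(=O)C[C@H]1CC[C@@H](C)C(=O)CCO[Si](C)(C)C(C)(C)C | intermediate
15 | methyl (1S,6R,8aR)-5-[2-(tert-butyldimethylsilyloxy)ethyl]-1,6-dimethyl-4-oxo-1,2,3,4,6,7,8,8a-octahydronaphthalene-1-carboxylate | COC(=O)[C@@]1(C)CCC(=O)C2=C(CCO[Si](C)(C)C(C)(C)C)[C@H](C)CC[C@@H]12 | intermediate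
16 | methyl (1S,4S,6R,8aR)-5-[2-(tert-butyldimethylsilyloxy)ethyl]-4-hydroxy-1,6-dimethyl-1,2,3,4,6,7,8,8a-octahydronaphthalene-1-carboxylate (key-step precursor) | COC(=O)[C@@]1(C)CC[C@H](O)C2=C(CCO[Si](C)(C)C(C)(C)C)[C@H](C)CC[C@@H]12 | intermediate
17 | methyl (1S,4S,4aR,5S,6R,8aR)-5-[2-(tert-butyldimethylsilyloxy)ethyl]-4-hydroxy-1,6-dimethyl-4a,5-methanodecahydronaphthalene-1-carboxylate (key-step product; C20 bridges C9 and C10) | COC(=O)[C@@]1(C)CC[C@H](O)[C@@]23C[C@]2(CCO[Si](C)(C)C(C)(C)C)[C@H](C)CC[C@@H]13 | intermediate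
18 | O-(1H-imidazol-1-ylcarbonothioyl) derivative of 17 at the C1 oxygen | COC(=O)[C@@]1(C)CC[C@H](OC(=S)n4ccnc4)[C@@]23C[C@]2(CCO[Si](C)(C)C(C)(C)C)[C@H](C)CC[C@@H]13 | intermediate
19 | methyl (1S,5S,6R,8aR)-5-[2-(tert-butyldimethylsilyloxy)ethyl]-1,5,6-trimethyl-1,2,3,5,6,7,8,8a-octahydronaphthalene-1-carboxylate | COC(=O)[C@@]1(C)CCC=C2[C@H]1CC[C@@H](C)[C@]2(C)CCO[Si](C)(C)C(C)(C)C | intermediate
20 | methyl (1S,5S,6R,8aR)-5-(2-hydroxyethyl)-1,5,6-trimethyl-1,2,3,5,6,7,8,8a-octahydronaphthalene-1-carboxylate | COC(=O)[C@@]1(C)CCC=C2[C@H]1CC[C@@H](C)[C@]2(C)CCO | intermediate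
21 | methyl (1S,5S,6R,8aR)-5-(2-iodoethyl)-1,5,6-trimethyl-1,2,3,5,6,7,8,8a-octahydronaphthalene-1-carboxylate | COC(=O)[C@@]1(C)CCC=C2[C@H]1CC[C@@H](C)[C@]2(C)CCI | intermediate
22 | methyl (1S,5S,6R,8aR)-5-(but-3-yn-1-yl)-1,5,6-trimethyl-1,2,3,5,6,7,8,8a-octahydronaphthalene-1-carboxylate | COC(=O)[C@@]1(C)CCC=C2[C@H]1CC[C@@H](C)[C@]2(C)CCC#C | intermediate
23 | (E)-alkenyl(dimethyl)alane from syn methylalumination of 22 (methyl on C13 and aluminium on C14; formed in the flask of step 17) | COC(=O)[C@@]1(C)CCC=C2[C@H]1CC[C@@H](C)[C@]2(C)CC/C(C)=C/[Al](C)C | intermediate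
24 | lithium butyl(dimethyl)alkenylaluminate derived from 23 (formed in the flask of step 17) | COC(=O)[C@@]1(C)CCC=C2[C@H]1CC[C@@H](C)[C@]2(C)CC/C(C)=C/[Al-](C)(C)CCCC.[Li+] | intermediate
25 | methyl (1S,5S,6R,8aR)-5-[(3E)-5-hydroxy-3-methylpent-3-en-1-yl]-1,5,6-trimethyl-1,2,3,5,6,7,8,8a-octahydronaphthalene-1-carboxylate | COC(=O)[C@@]1(C)CCC=C2[C@H]1CC[C@@H](C)[C@]2(C)CC/C(C)=C/CO | intermediate
26 | methyl (1S,5S,6R,8aR)-5-[(3E)-5-(formyloxy)-3-methylpent-3-en-1-yl]-1,5,6-trimethyl-1,2,3,5,6,7,8,8a-octahydronaphthalene-1-carboxylate (CNP0188193.1; 4S,5R,8R,9S,13E in halimane numbering) | COC(=O)[C@@]1(C)CCC=C2[C@H]1CC[C@@H](C)[C@]2(C)CC/C(C)=C/COC=O | target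

Total step count: 18. Longest linear sequence: 18 steps (1 to 26; 2, 8 and 10 are bought).

Steps most likely to fail

Step 6. The cinchona catalyst may discriminate poorly between the faces of the enolate of an acyclic methyl β-keto ester, so that control at the C4 quaternary centre is lost and both C4 epimers are carried into ring A. The fallback replaces catalyst control by auxiliary control and sets out from 9. Condensation of 9 with (R)-valine diethylamide (cat. HCl, molecular sieves, PhMe) should give the hydrogen-bonded Z-enamino ester F1. Addition of F1 to 10 with Cu(OAc)2·H2O (5 mol%) in acetone, where the copper chelate of the auxiliary shields one face of the enamine, should give the imine F2. Aqueous acid hydrolysis in the same flask releases the auxiliary and comes back to the route at 11, which is cyclised to 12 by the pyrrolidine/AcOH stage of step 6.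

Step 7. Hydrogen delivery may show poor facial selectivity, because the methyl and ester groups on C4 differ little in size toward the metal surface; this would give the C5 epimer. The fallback uses hydroxyl-directed homogeneous hydrogenation and sets out from 12. Corey–Bakshi–Shibata reduction with the same (R)-oxazaborolidine and BH3·SMe2 should give the allylic alcohol F3, with the C1 hydroxyl on the face of the C4 methyl. [Ir(cod)(PCy3)(py)]PF6 under H2 in CH2Cl2 then binds that hydroxyl and transfers hydrogen to the same face of C5=C10, giving the saturated alcohol F4 with C5 secured. Dess–Martin oxidation gives the keto benzyl ether F5, and hydrogenolysis of the benzyl group (H2, Pd(OH)2/C, EtOAc) comes back to the route at 13.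

Step 9. During the condensation the chain ketone may enolise toward C8 (epimerisation), or the silyloxy group may be lost by β-elimination. The fallback separates a kinetic aldol addition from the elimination and sets out from 14. Soft enolisation with TiCl4 and Bu3N in CH2Cl2 at −78 °C should engage only the ring ketone and add C10 to the C9 ketone, giving the β-hydroxy ketone F6. Trifluoroacetylation of the tertiary alcohol (trifluoroacetic anhydride, pyridine, DMAP) gives the trifluoroacetate F7, and DBU removes trifluoroacetic acid across C9–C10 by an E1cB pathway, coming back to the route at 15.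

Further compounds
F1 | step 6 | methyl (2Z,6R,7S)-7-(benzyloxy)-9-(tert-butyldimethylsilyloxy)-3-{[(2R)-1-(diethylamino)-3-methyl-1-oxobutan-2-yl]amino}-2,6-dimethylnon-2-enoate | COC(=O)/C(C)=C(\N[C@H](C(C)C)C(=O)N(CC)CC)CC[C@@H](C)[C@@H](OCc1ccccc1)CCO[Si](C)(C)C(C)(C)C
F2 | step 6 | methyl (2S,6R,7S)-7-(benzyloxy)-9-(tert-butyldimethylsilyloxy)-3-{[(2R)-1-(diethylamino)-3-methyl-1-oxobutan-2-yl]imino}-2,6-dimethyl-2-(3-oxobutyl)nonanoate | COC(=O)[C@@](C)(CCC(C)=O)C(=N[C@H](C(C)C)C(=O)N(CC)CC)CC[C@@H](C)[C@@H](OCc1ccccc1)CCO[Si](C)(C)C(C)(C)C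
F3 | step 7 | methyl (1S,4S)-2-[(3R,4S)-4-(benzyloxy)-6-(tert-butyldimethylsilyloxy)-3-methylhexyl]-4-hydroxy-1-methylcyclohex-2-ene-1-carboxylate | COC(=O)[C@@]1(C)CC[C@H](O)C=C1CC[C@@H](C)[C@@H](OCc1ccccc1)CCO[Si](C)(C)C(C)(C)C
F4 | step 7 | methyl (1S,2R,4S)-2-[(3R,4S)-4-(benzyloxy)-6-(tert-butyldimethylsilyloxy)-3-methylhexyl]-4-hydroxy-1-methylcyclohexane-1-carboxylate | COC(=O)[C@@]1(C)CC[C@H](O)C[C@H]1CC[C@@H](C)[C@@H](OCc1ccccc1)CCO[Si](C)(C)C(C)(C)C
F5 | step 7 | methyl (1S,2R)-2-[(3R,4S)-4-(benzyloxy)-6-(tert-butyldimethylsilyloxy)-3-methylhexyl]-1-methyl-4-oxocyclohexane-1-carboxylate | COC(=O)[C@@]1(C)CCC(=O)C[C@H]1CC[C@@H](C)[C@@H](OCc1ccccc1)CCO[Si](C)(C)C(C)(C)C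
F6 | step 9 | methyl (1S,6R,8aR)-5-[2-(tert-butyldimethylsilyloxy)ethyl]-5-hydroxy-1,6-dimethyl-4-oxodecahydronaphthalene-1-carboxylate (C4a and C5 not defined) | COC(=O)[C@@]1(C)CCC(=O)C2C(O)(CCO[Si](C)(C)C(C)(C)C)[C@H](C)CC[C@@H]12
F7 | step 9 | methyl (1S,6R,8aR)-5-[2-(tert-butyldimethylsilyloxy)ethyl]-1,6-dimethyl-4-oxo-5-(trifluoroacetoxy)decahydronaphthalene-1-carboxylate (C4a and C5 not defined) | COC(=O)[C@@]1(C)CCC(=O)C2C(OC(=O)C(F)(F)F)(CCO[Si](C)(C)C(C)(C)C)[C@H](C)CC[C@@H]12
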